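## Structural features

The target is a trimer of three 24-norfriedelane (celastroid) units with one common backbone: trans-fused rings B/C and C/D, a cis-fused D/E decalin, methyl-bearing quaternary carbons C9, C13, C14 and C17, H18β, and C20 with a β-methyl and the α-CO2Me group (C29). Unit A (one end) keeps a cross-conjugated 1(10),5,7-trien-2-one in rings A/B. Units B (centre) and C (other end) have an aromatic ring A with a C4 methyl and oxygen at C2 and C3; unit C has a saturated ring B (8α-H), and unit B carries oxygen at C6 and C7 (both α, cis) next to C8 (α-H) and quaternary C9. Two cis-fused 1,4-benzodioxane rings join the units: O3 and O2 of unit B are bound to C3 (a hemiketal carbon with β-OH) and C4 (β-methyl) of unit A, and O3 and O2 of unit C are bound to C6 and C7 of unit B. Neighbouring stereocentres are C3/C4 in unit A, the run C6–C7–C8–C9 in unit B, C8/C9 in unit C, and the C13/C14 and C17/C18 pairs in every unit. Fragile points are the hemiketal and trienone of unit A, the benzylic aryl ether at C6 of unit B (para to the C2 oxygen, so ionisable once that oxygen is free), the air-sensitive catechol stages and, under strong acid, the methyl-shift-prone backbone. All three units share the backbone of one purchasable hydroxy quinone methide, so the real difficulty is the two dioxanes: which oxygen goes to which carbon, and from which face. The key step exploits the B/C dioxane, whose two aryl–O bonds (C2 of unit C to O7, C3 of unit C to O6 of unit B) can be cut on the aryl side to leave a cis-6α,7α-diol and an ortho-dielectrophilic arene.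

## Logic of the disconnections

18 is cut at the O–C3 and O–C4 bonds of its trienone unit (retro hetero-Diels–Alder). These two bonds form a hemiketal/ether pair that one suprafacial addition of a heterodiene to an enol can make, and the cut removes a whole triterpene unit, two stereocentres and the hemiketal at once. It leads to 17 and 1. The forward step must control which quinone oxygen meets C4 and which face of 1 is attacked, and 17 must be trapped as it forms.

17 goes back to 16 and, through 15, to 14; only the oxidation level of ring A and two acetal groups change. The catechol stays masked during all C–O bond construction. The demand is an unmasking without Brønsted acid, so that the benzylic C6–O bond is not ionised.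

14 is cut at both aryl–O bonds of the B/C dioxane (C2–O7 and C3–O6), giving 7 and 12. Cutting on the aryl side leaves both carbinol stereocentres untouched, so they can be set on a monomer, and it halves the molecule. The forward step needs two C–O couplings in a fixed order through 13: the C2 halide with O7, then the C3 sulfonate with O6. Checked atom by atom against 18, the structures 7, 12 and 14 need no change in constitution or configuration; what is strengthened is the origin of the regiocontrol (temperature staging and a check at the stage of 13).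

7 is simplified by removing the C6–O and C7–O bonds to give 6, and 6 by saturating C6–C7 to give 5. A cis diol on one face maps onto one syn dihydroxylation of an alkene whose faces differ strongly. The demands are dehydrogenation only at the benzylic C6–C7 position and attack of the oxidant on the α face.

12 is traced back by removing the sulfonyl group (11), the iodine (10) and the acetal (9), and by restoring an oxygen function at C2 (8), which comes from 4. The C3 oxygen is kept throughout. The C2 oxygen is exchanged for iodine by way of C2–H, because ortho-iodination of a phenol with its other ortho and para positions blocked is unambiguous. The demand is that O2 and O3 are already distinguishable in 4.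

5 and 8 both arise from 4. 4 is traced to 2 by loss of two molecules of hydrogen (through 3), and 2 to 1 by loss of the acetal. In 1 only O3 bears a proton, so marking it first fixes the O2/O3 pattern for both branches. The demand is that hydrogen adds to C8 from the α face. The backbone centres C9, C13, C14, C17, C18 and C20 of all three units come from 1; C8 (units B and C) is set in step 2, C6 and C7 in step 5, and C3 and C4 of unit A in step 13.

## Other disconnections considered

Alternative 1: The cut lies inside one monomer, at C8–C14 and C9–C10. In the forward sense a Lewis acid would ionise the tertiary allylic alcohol of polyene A1; the E alkene would close ring C on C14 and the arene would close ring B on the C9 cation, giving A2.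
- In its favour: two rings and the C8, C9 and C14 centres in one step, with the trans B/C fusion dictated by alkene geometry. The supply is fully synthetic and open to unnatural analogues; on this point the alternative is the better plan.
- Against it here: A1 needs an enantiopure cis-decalin with quaternary C13, C17 and C20 before any problem of the trimer is touched. Cations flanked by quaternary carbons in this skeleton invite methyl shifts. The arene arrives with two like ether groups, so the C2/C3 distinction needed for 12 must be created later.
- Comparison: structurally, A2 after hydrogenation of its 15,16-alkene and ether exchange is the analogue of 5, so from there both plans are equal and use steps 4, 5 and 11 to 13. Mechanistically it risks a cationic cascade where the chosen plan needs a hydrogenation. In step count it needs well over a dozen steps to reach the stage that 1 reaches in two.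

Alternative 2: The cut is at C5–C6 and C9–C10. A fluoride source would release the aryne from A4, which would add across the vinylcyclohexene diene A3 to give A5.
- In its favour: it is convergent, forms ring B and the benzylic quaternary C9 in one step, and lets arene and terpenoid part be varied independently, which is a better point than the chosen plan offers. A5 is the dimethyl-ether analogue of 3 and would enter the chosen route at the hydrogenation of step 2, an equal point.
- Against it here: an unsymmetrical aryne meets an unsymmetrical, hindered diene (C5 must bond to the CH2 terminus and C10 to the fully substituted C9), so regiochemistry, the face at C9 and competing ene reaction are all open. A3 still requires the C/D/E tricycle with five stereocentres. O2 and O3 again arrive undifferentiated.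
- Comparison: same late structures; a pericyclic step with two open selectivities against none in the chosen plan; many more steps.

Alternative 3: The cut is at C1–C2, C3–C4 and C5–C10, so rings A and B are made together. A cyclopentadienylcobalt catalyst under irradiation would co-cyclise diyne A6 with alkyne A7 to give A8.
- In its favour: the C4 methyl and two ipso-functionalisable C–B bonds at C2 and C3 are placed by construction. Oxidation of both gives the unit B catechol, so for that stage it is the equal of the chosen plan. It is better in leaving C2 and C3 open to substituents other than oxygen.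
- Against it here: the two C–B bonds are alike, so converting them into C2–I and C3–OTf is harder than starting from oxygens that already differ. A6 needs the trans C8/C9 pair with a quaternary ethynyl carbon, so most of the stereochemical work comes before the key step. Two bulky partners must meet on cobalt.
- Comparison: same monomer structures; metallacycle chemistry with a hindered alkyne against simple functional-group changes; the longest of the three routes.

Key step: step 11

Remark: pristimerin (1), a catalogue natural product (the methyl ester of celastrol) and already the dienophile of the last step, is taken as the single chiral starting material for all three units; this replaces some thirty steps of monomer construction at the price of relying on an isolated terpenoid.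

## Steps

Step 1
Reactants: 1 pristimerin (methyl 3-hydroxy-2-oxo-24-norfriedela-1(10),3,5,7-tetraen-29-oate)
Product: 2 3-O-(methoxymethyl)pristimerin (methyl 3-(methoxymethoxy)-2-oxo-24-norfriedela-1(10),3,5,7-tetraen-29-oate)
Conditions: MOMCl, iPr2NEt, CH2Cl2, 0 °C to rt
Reagents that add atoms: chloromethyl methyl ether (MOMCl), COCCl
Why: Williamson-type O-alkylation of the acidic C3 enol of the hydroxy quinone methide; only this oxygen carries a proton, so O3 is marked against O2 from here on, and no stereocentre is touched.

Step 2
Reactants: 2 3-O-(methoxymethyl)pristimerin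
Product: 4 methyl 2-hydroxy-3-(methoxymethoxy)-24-norfriedela-1,3,5(10)-trien-29-oate (8α-H), via 7-ene phenol 3 (not isolated)
Conditions: H2 (5 bar), Pd/C (10 % Pd), EtOAc–EtOH, 40 °C
Reagents that add atoms: none
Why: Heterogeneous hydrogenation in two stages in one flask: 1,6-addition of H2 to the quinone methide aromatises ring A (phenol 3), then syn addition to the hindered C7=C8 alkene should occur from the α face, because the β face of C8 is covered by the axial methyl groups on C9 and C14; this sets 8α-H (trans B/C fusion), and no acid is present that could start backbone rearrangement.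

Step 3
Reactants: 4 methyl 2-hydroxy-3-(methoxymethoxy)-24-norfriedela-1,3,5(10)-trien-29-oate
Product: 5 methyl 2,3-bis(methoxymethoxy)-24-norfriedela-1,3,5(10)-trien-29-oate
Conditions: MOMCl, iPr2NEt, CH2Cl2, rt
Reagents that add atoms: chloromethyl methyl ether (MOMCl), COCCl
Why: Williamson-type alkylation of the C2 phenol; the bis-acetal is inert to DDQ, OsO4, carbonate base and palladium in the steps that follow.

Step 4
Reactants: 5 methyl 2,3-bis(methoxymethoxy)-24-norfriedela-1,3,5(10)-trien-29-oate
Product: 6 methyl 2,3-bis(methoxymethoxy)-24-norfriedela-1,3,5(10),6-tetraen-29-oate (8α-H)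
Conditions: DDQ (1.2 equiv), 1,4-dioxane (dry), 80 °C
Reagents that add atoms: none
Why: DDQ benzylic dehydrogenation: hydride is abstracted from C6, which is para to the C2 oxygen, and loss of H7 gives the conjugated styrene; C9 is quaternary, so no aromatisation can follow, and C8 is not involved.

Step 5
Reactants: 6 methyl 2,3-bis(methoxymethoxy)-24-norfriedela-1,3,5(10),6-tetraen-29-oate
Product: 7 methyl 6α,7α-dihydroxy-2,3-bis(methoxymethoxy)-24-norfriedela-1,3,5(10)-trien-29-oate
Conditions: OsO4 (5 mol %), NMO, acetone–H2O, rt
Reagents that add atoms: osmium tetroxide, O=[Os](=O)(=O)=O; N-methylmorpholine N-oxide, C[N+]1([O-])CCOCC1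
Why: Catalytic OsO4 cis-dihydroxylation: the suprafacial [3+2] addition fixes the cis relation of C6 and C7, and attack on the α face, anti to the axial C9β methyl group, should make both hydroxyls α.

Step 6
Reactants: 4 methyl 2-hydroxy-3-(methoxymethoxy)-24-norfriedela-1,3,5(10)-trien-29-oate
Product: 8 methyl 3-(methoxymethoxy)-2-(trifluoromethylsulfonyloxy)-24-norfriedela-1,3,5(10)-trien-29-oate
Conditions: Tf2O, pyridine, CH2Cl2, 0 °C
Reagents that add atoms: triflic anhydride, O=S(=O)(OS(=O)(=O)C(F)(F)F)C(F)(F)F
Why: O-Sulfonylation of the only free phenol; O3 is blocked, so the triflate can only go to C2.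

Step 7
Reactants: 8 methyl 3-(methoxymethoxy)-2-(trifluoromethylsulfonyloxy)-24-norfriedela-1,3,5(10)-trien-29-oate
Product: 9 methyl 3-(methoxymethoxy)-24-norfriedela-1,3,5(10)-trien-29-oate
Conditions: Pd(OAc)2, PPh3, HCO2H, Et3N, DMF, 70 °C
Reagents that add atoms: none
Why: Palladium-catalysed formate reduction of an aryl triflate (oxidative addition, formate exchange, decarboxylation, C–H reductive elimination) removes the C2 oxygen and leaves C2–H for the later iodination.

Step 8
Reactants: 9 methyl 3-(methoxymethoxy)-24-norfriedela-1,3,5(10)-trien-29-oate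
Product: 10 methyl 3-hydroxy-24-norfriedela-1,3,5(10)-trien-29-oate
Conditions: HCl (3 M aq.), MeOH–THF, 50 °C
Reagents that add atoms: none
Why: Acid-catalysed acetal exchange with methanol frees the C3 phenol; this monomer has no acid-sensitive benzylic oxygen and the hindered tertiary ester is stable.

Step 9
Reactants: 10 methyl 3-hydroxy-24-norfriedela-1,3,5(10)-trien-29-oate
Product: 11 methyl 3-hydroxy-2-iodo-24-norfriedela-1,3,5(10)-trien-29-oate
Conditions: NIS, TsOH (cat.), MeCN, 0 °C
Reagents that add atoms: N-iodosuccinimide, O=C1CCC(=O)N1I
Why: Electrophilic aromatic iodination ortho to the phenol; C4 carries the methyl group and the para position C10 is the ring-fusion carbon, so C2 is the only activated free position.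

Step 10
Reactants: 11 methyl 3-hydroxy-2-iodo-24-norfriedela-1,3,5(10)-trien-29-oate
Product: 12 methyl 2-iodo-3-(trifluoromethylsulfonyloxy)-24-norfriedela-1,3,5(10)-trien-29-oate
Conditions: Tf2O, pyridine, CH2Cl2, 0 °C
Reagents that add atoms: triflic anhydride, O=S(=O)(OS(=O)(=O)C(F)(F)F)C(F)(F)F
Why: O-Sulfonylation of the phenol gives the ortho-dielectrophile; iodide and triflate differ widely in rate of oxidative addition and can be addressed one after the other.

Step 11
Reactants: 7 methyl 6α,7α-dihydroxy-2,3-bis(methoxymethoxy)-24-norfriedela-1,3,5(10)-trien-29-oate; 12 methyl 2-iodo-3-(trifluoromethylsulfonyloxy)-24-norfriedela-1,3,5(10)-trien-29-oate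
Product: 14 B/C dimer with a cis-fused 1,4-benzodioxane (O6 of unit B on C3 and O7 of unit B on C2 of unit C; unit B catechol as bis(methoxymethyl) ether), via mono-aryl ether 13 (not isolated)
Conditions: Pd(OAc)2 (10 mol %), RockPhos (20 mol %), Cs2CO3 (3 equiv), toluene, 4 Å MS, 50 °C, then 100 °C
Reagents that add atoms: none
Why: Buchwald–Hartwig etherification run twice in one flask: zerovalent palladium (formed from Pd(OAc)2 and the phosphine RockPhos, 2-(di-tert-butylphosphino)-3-methoxy-6-methyl-2′,4′,6′-triisopropylbiphenyl) inserts into the C2–I bond of 12 at 50 °C, where the C3–OTf bond is still inert; the alcohol binds divalent palladium, Cs2CO3 removes its proton and C–O reductive elimination gives aryl ether 13. At 100 °C the catalyst inserts into the neighbouring C3–OTf bond, the C6 alkoxide binds intramolecularly and reductive elimination from a seven-membered oxapalladacycle closes the six-membered 1,4-dioxane ring. The closest known reactions are the intermolecular coupling of secondary alcohols with aryl halides under bulky di-tert-butylbiarylphosphine ligands and the intramolecular closure of halo- or sulfonyloxy-aryl alcohols to 1,4-benzodioxanes. No stereocentre is formed: neither carbinol carbon takes part in bond making or breaking, so C6 and C7 keep the cis-6α,7α configuration of 7. Two selectivities are needed: iodide before triflate, secured by the large rate gap in oxidative addition and by the temperature staging, and the C7 hydroxyl before the C6 hydroxyl, favoured because the C7 hydroxyl is equatorial and non-benzylic whereas the C6 hydroxyl is pseudo-axial and flanked by the ortho,ortho′-disubstituted arene. Since the second preference is only a bias, the constitution of 13 is to be checked on an aliquot (HMBC from H7 to C2 of unit C) before heating. The bulky ligand should favour C–O reductive elimination over β-hydride elimination of the secondary alkoxides, and the weak, insoluble base should spare the triflate and the esters.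

Step 12
Reactants: 14 B/C dimer, unit B catechol as bis(methoxymethyl) ether
Product: 16 B/C dimer with free 2,3-catechol on unit B, via bis(trimethylsilyl) ether 15 (not isolated)
Conditions: TMSOTf, 2,2′-bipyridyl, CH2Cl2, 0 °C; then H2O
Reagents that add atoms: none
Why: Lewis-acid acetal cleavage buffered by 2,2′-bipyridyl converts the aryl MOM ethers into aryl trimethylsilyl ethers 15, which water hydrolyses; no Brønsted acid and no external nucleophile are present, so the benzylic C6–O aryl ether para to the freed oxygen should survive, and 16 is used at once.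

Step 13
Reactants: 16 B/C dimer with free 2,3-catechol on unit B; 1 pristimerin (3 equiv)
Product: 18 target trimer CNP0359256.2, via o-quinone 17 (not isolated)
Conditions: Ag2O, CH2Cl2, 4 Å MS, 0 °C to rt, dark, oxidant added last
Reagents that add atoms: none
Why: Ag2O oxidises the catechol to o-quinone 17, which is trapped as the electron-poor heterodiene in an inverse-electron-demand hetero-Diels–Alder reaction with the C3=C4 enol double bond of 1; the concerted suprafacial addition makes the new dioxane cis-fused and gives the C3 hemiketal directly. The less hindered O2 of unit B should bond to the fully substituted C4 and O3 to C3, and approach to the α face of 1, away from its C9β methyl group, should give 3β-OH and 4β-methyl.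

## Compound list

1 | pristimerin, methyl 3-hydroxy-2-oxo-24-norfriedela-1(10),3,5,7-tetraen-29-oate | COC(=O)[C@]1(C)CC[C@]2(C)CC[C@]3(C)C4=CC=C5C(C)=C(O)C(=O)C=C5[C@]4(C)CC[C@@]3(C)[C@@H]2C1 | starting material
2 | 3-O-(methoxymethyl)pristimerin | COC(=O)[C@]1(C)CC[C@]2(C)CC[C@]3(C)C4=CC=C5C(C)=C(OCOC)C(=O)C=C5[C@]4(C)CC[C@@]3(C)[C@@H]2C1 | intermediate
3 | methyl 2-hydroxy-3-(methoxymethoxy)-24-norfriedela-1,3,5(10),7-tetraen-29-oate (not isolated) | COCOc1c(O)cc2c(c1C)CC=C3[C@@]2(C)CC[C@@]4(C)[C@@H]5C[C@](C)(C(=O)OC)CC[C@]5(C)CC[C@]34C | intermediate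
4 | methyl 2-hydroxy-3-(methoxymethoxy)-24-norfriedela-1,3,5(10)-trien-29-oate (8α-H) | COCOc1c(O)cc2c(c1C)CC[C@H]3[C@@]2(C)CC[C@@]4(C)[C@@H]5C[C@](C)(C(=O)OC)CC[C@]5(C)CC[C@]34C | intermediate
5 | methyl 2,3-bis(methoxymethoxy)-24-norfriedela-1,3,5(10)-trien-29-oate | COCOc1c(OCOC)cc2c(c1C)CC[C@H]3[C@@]2(C)CC[C@@]4(C)[C@@H]5C[C@](C)(C(=O)OC)CC[C@]5(C)CC[C@]34C | intermediate
6 | methyl 2,3-bis(methoxymethoxy)-24-norfriedela-1,3,5(10),6-tetraen-29-oate | COCOc1c(OCOC)cc2c(c1C)C=C[C@H]3[C@@]2(C)CC[C@@]4(C)[C@@H]5C[C@](C)(C(=O)OC)CC[C@]5(C)CC[C@]34C | intermediate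
7 | methyl 6α,7α-dihydroxy-2,3-bis(methoxymethoxy)-24-norfriedela-1,3,5(10)-trien-29-oate | COCOc1c(OCOC)cc2c(c1C)[C@@H](O)[C@@H](O)[C@H]3[C@@]2(C)CC[C@@]4(C)[C@@H]5C[C@](C)(C(=O)OC)CC[C@]5(C)CC[C@]34C | intermediate
8 | methyl 3-(methoxymethoxy)-2-(trifluoromethylsulfonyloxy)-24-norfriedela-1,3,5(10)-trien-29-oate | COCOc1c(OS(=O)(=O)C(F)(F)F)cc2c(c1C)CC[C@H]3[C@@]2(C)CC[C@@]4(C)[C@@H]5C[C@](C)(C(=O)OC)CC[C@]5(C)CC[C@]34C | intermediate
9 | methyl 3-(methoxymethoxy)-24-norfriedela-1,3,5(10)-trien-29-oate | COCOc1ccc2c(c1C)CC[C@H]3[C@@]2(C)CC[C@@]4(C)[C@@H]5C[C@](C)(C(=O)OC)CC[C@]5(C)CC[C@]34C | intermediate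
10 | methyl 3-hydroxy-24-norfriedela-1,3,5(10)-trien-29-oate | Cc1c(O)ccc2c1CC[C@H]3[C@@]2(C)CC[C@@]4(C)[C@@H]5C[C@](C)(C(=O)OC)CC[C@]5(C)CC[C@]34C | intermediate
11 | methyl 3-hydroxy-2-iodo-24-norfriedela-1,3,5(10)-trien-29-oate | Cc1c(O)c(I)cc2c1CC[C@H]3[C@@]2(C)CC[C@@]4(C)[C@@H]5C[C@](C)(C(=O)OC)CC[C@]5(C)CC[C@]34C | intermediate
12 | methyl 2-iodo-3-(trifluoromethylsulfonyloxy)-24-norfriedela-1,3,5(10)-trien-29-oate | Cc1c(OS(=O)(=O)C(F)(F)F)c(I)cc2c1CC[C@H]3[C@@]2(C)CC[C@@]4(C)[C@@H]5C[C@](C)(C(=O)OC)CC[C@]5(C)CC[C@]34C | intermediate
13 | mono-aryl ether: O7 of unit B (6α-OH free, 2,3-bis-MOM) bound to C2 of unit C, which keeps its C3 triflate (not isolated) | COCOc1c(OCOC)cc2c(c1C)[C@@H](O)[C@@H](Oc3cc4c(c(C)c3OS(=O)(=O)C(F)(F)F)CC[C@H]3[C@@]4(C)CC[C@@]4(C)[C@@H]5C[C@](C)(C(=O)OC)CC[C@]5(C)CC[C@]34C)[C@H]3[C@@]2(C)CC[C@@]4(C)[C@@H]5C[C@](C)(C(=O)OC)CC[C@]5(C)CC[C@]34C | intermediate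
14 | B/C benzodioxane dimer, unit B catechol as bis(methoxymethyl) ether | COCOc7c(cc8c(c7C)[C@H]7Oc9c(cc%10c(c9C)CC[C@H]9[C@@]%10(C)CC[C@@]%10(C)[C@@H]%11C[C@](C)(C(=O)OC)CC[C@]%11(C)CC[C@]9%10C)O[C@H]7[C@H]7[C@@]8(C)CC[C@@]8(C)[C@@H]9C[C@](C)(C(=O)OC)CC[C@]9(C)CC[C@]78C)OCOC | intermediate
15 | B/C benzodioxane dimer, unit B catechol as bis(trimethylsilyl) ether (not isolated) | C[Si](C)(C)Oc7c(cc8c(c7C)[C@H]7Oc9c(cc%10c(c9C)CC[C@H]9[C@@]%10(C)CC[C@@]%10(C)[C@@H]%11C[C@](C)(C(=O)OC)CC[C@]%11(C)CC[C@]9%10C)O[C@H]7[C@H]7[C@@]8(C)CC[C@@]8(C)[C@@H]9C[C@](C)(C(=O)OC)CC[C@]9(C)CC[C@]78C)O[Si](C)(C)C | intermediate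
16 | B/C benzodioxane dimer, unit B as free 2,3-catechol | Oc7c(cc8c(c7C)[C@H]7Oc9c(cc%10c(c9C)CC[C@H]9[C@@]%10(C)CC[C@@]%10(C)[C@@H]%11C[C@](C)(C(=O)OC)CC[C@]%11(C)CC[C@]9%10C)O[C@H]7[C@H]7[C@@]8(C)CC[C@@]8(C)[C@@H]9C[C@](C)(C(=O)OC)CC[C@]9(C)CC[C@]78C)O | intermediate
17 | B/C benzodioxane dimer, unit B ring A as 1(10),4-diene-2,3-dione (o-quinone, not isolated) | O=C7C(=O)C=C8C(=C7C)[C@H]7Oc9c(cc%10c(c9C)CC[C@H]9[C@@]%10(C)CC[C@@]%10(C)[C@@H]%11C[C@](C)(C(=O)OC)CC[C@]%11(C)CC[C@]9%10C)O[C@H]7[C@H]7[C@@]8(C)CC[C@@]8(C)[C@@H]9C[C@](C)(C(=O)OC)CC[C@]9(C)CC[C@]78C | intermediate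
18 | target trimer CNP0359256.2 (A/B dioxane: O3 of unit B on C3 and O2 of unit B on C4 of unit A, both on the α face; 3β-OH, 4β-Me) | COC(=O)[C@]1(C)CC[C@]2(C)CC[C@]3(C)C4=CC=C5C(=CC(=O)[C@@]6(O)Oc7c(cc8c(c7C)[C@H]7Oc9c(cc%10c(c9C)CC[C@H]9[C@@]%10(C)CC[C@@]%10(C)[C@@H]%11C[C@](C)(C(=O)OC)CC[C@]%11(C)CC[C@]9%10C)O[C@H]7[C@H]7[C@@]8(C)CC[C@@]8(C)[C@@H]9C[C@](C)(C(=O)OC)CC[C@]9(C)CC[C@]78C)O[C@@]56C)[C@]4(C)CC[C@@]3(C)[C@@H]2C1 | target

## Step count and least certain steps

Total: 13 steps. Longest linear sequence: 10 steps (steps 1, 2, 6, 7, 8, 9, 10, 11, 12, 13).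

Step 11 (key step). Most likely failures: the first etherification takes place at the C6 instead of the C7 hydroxyl (loss of regiocontrol); the palladium alkoxide undergoes β-hydride elimination, which oxidises the carbinol and reduces the iodide; or the triflate is cleaved at sulfur before ring closure.

Step 2. Most likely failures: incomplete saturation of the hindered trisubstituted C7=C8 bond, or erosion of facial selectivity at C8 under forcing conditions. Fallback from 2: reduce the quinone methide with NaBH4 (1,6-hydride addition) and isolate 3, then saturate C7=C8 by metal-hydride hydrogen-atom transfer (Mn(dpm)3, PhSiH3, tert-butyl hydroperoxide, iPrOH). This is a stepwise radical process under thermodynamic control in place of surface hydrogenation, with hydrogen again delivered to the C8 radical on the open α face; it returns at 4.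

Step 4. Most likely failures: over-oxidation (a second hydride abstraction at the allylic C8–H followed by methyl migration), or sluggish abstraction because peri strain with the C4 methyl group twists the benzylic cation. Fallback from 5: benzylic oxidation (CrO3, 3,5-dimethylpyrazole, CH2Cl2) to methyl 2,3-bis(methoxymethoxy)-6-oxo-24-norfriedela-1,3,5(10)-trien-29-oate F1; reduction with NaBH4 to the 6β-alcohol F2; dehydration with the Burgess reagent to return at 6.

Step 13. Most likely failures: tautomerisation or decomposition of the o-quinone before it is trapped (its C6–H is vinylogously acidic), or poor regio- and facial selectivity of the cycloaddition. Fallback, an ionic two-bond annulation of known type (catechol plus α-halo ketone), setting out from 16 and 1: brominate 1 at C4 with NBS to the α-bromo-1,2-diketone methyl 4α-bromo-2,3-dioxo-24-norfriedela-1(10),5,7-trien-29-oate F3. Then combine 16 and F3 with AgOTf and 2,6-di-tert-butylpyridine at −40 °C, so that O2 of unit B replaces bromide at C4 on the α face and O3 adds to the C3 carbonyl as the hemiketal; this returns at 18.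

## Further compounds

F0 | step 2 | none | none
F1 | step 4 | methyl 2,3-bis(methoxymethoxy)-6-oxo-24-norfriedela-1,3,5(10)-trien-29-oate | COCOc1c(OCOC)cc2c(c1C)C(=O)C[C@H]3[C@@]2(C)CC[C@@]4(C)[C@@H]5C[C@](C)(C(=O)OC)CC[C@]5(C)CC[C@]34C
F2 | step 4 | methyl 6β-hydroxy-2,3-bis(methoxymethoxy)-24-norfriedela-1,3,5(10)-trien-29-oate | COCOc1c(OCOC)cc2c(c1C)[C@H](O)C[C@H]3[C@@]2(C)CC[C@@]4(C)[C@@H]5C[C@](C)(C(=O)OC)CC[C@]5(C)CC[C@]34C
F3 | step 13 | methyl 4α-bromo-2,3-dioxo-24-norfriedela-1(10),5,7-trien-29-oate | COC(=O)[C@]1(C)CC[C@]2(C)CC[C@]3(C)C4=CC=C5C(=CC(=O)C(=O)[C@@]5(C)Br)[C@]4(C)CC[C@@]3(C)[C@@H]2C1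
A1 | alternative 1 | cyclisation substrate: cis-D/E decalin with C14 tertiary allylic alcohol, 15,16-alkene and the E-configured C8=C9 aryl-terminated side chain on C13 | COc1c(OC)ccc(CC/C=C(\C)CC[C@@]2(C)[C@@H]3C[C@](C)(C(=O)OC)CC[C@]3(C)C=CC2(C)O)c1C
A2 | alternative 1 | 15,16-didehydro unit C monomer, catechol dimethyl ether | COc1c(OC)cc2c(c1C)CC[C@H]3[C@@]2(C)CC[C@@]4(C)[C@@H]5C[C@](C)(C(=O)OC)CC[C@]5(C)C=C[C@]34C
A3 | alternative 2 | C/D/E tricycle with the C6=C7–C8=C9 vinylcyclohexene diene | C=CC1=C(C)CC[C@@]2(C)[C@@H]3C[C@](C)(C(=O)OC)CC[C@]3(C)CC[C@]12C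
A4 | alternative 2 | aryne precursor, 4,5-dimethoxy-3-methyl-2-(trimethylsilyl)phenyl triflate | COc1cc(OS(=O)(=O)C(F)(F)F)c([Si](C)(C)C)c(C)c1OC
A5 | alternative 2 | 7-ene pentacyclic catechol dimethyl ether | COc1c(OC)cc2c(c1C)CC=C3[C@@]2(C)CC[C@@]4(C)[C@@H]5C[C@](C)(C(=O)OC)CC[C@]5(C)CC[C@]34C
A6 | alternative 3 | C/D/E tricycle with C9 ethynyl and C8 pent-3-ynyl groups | CC#CCC[C@H]1[C@](C)(C#C)CC[C@@]2(C)[C@@H]3C[C@](C)(C(=O)OC)CC[C@]3(C)CC[C@]12C
A7 | alternative 3 | bis(pinacolboryl)acetylene | CC1(C)OB(C#CB2OC(C)(C)C(C)(C)O2)OC1(C)C
A8 | alternative 3 | 2,3-bis(pinacolboryl) unit C arene | Cc1c(B6OC(C)(C)C(C)(C)O6)c(B7OC(C)(C)C(C)(C)O7)cc2c1CC[C@H]3[C@@]2(C)CC[C@@]4(C)[C@@H]5C[C@](C)(C(=O)OC)CC[C@]5(C)CC[C@]34C
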